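(The runs are calculated for substances that don't exist; scatter was added.)

Friday's run still holds 64.6% of its substrate at 8.00 h, yet its target gains just 1 percentage point over the last 2.00 h.

| flask | substrate | reagent | free catalyst | remark |
|---|---|---|---|---|
| Saturday's | 0.050 M | 0.90 equiv | 0.5 mol% | run made earlier |
| Monday's | 0.075 M | 0.90 equiv | 0.5 mol% | run made earlier |
| Friday's | 0.10 M | 1.8 equiv | 0.5 mol% | run made earlier |
| flask | 0.10 M | 0.900 equiv | 0.5 mol% |  |

| run | time / h | target / % | substrate / % |
|---|---|---|---|
| Saturday's | 1.33 | 1.0 | 88.6 |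
| Saturday's | 2.50 | 2.2 | 85.6 |
| Saturday's | 4.00 | 4.3 | 83.5 |
| Saturday's | 5.00 | 3.8 | 81.2 |
| Saturday's | 6.00 | 4.8 | 80.8 |
| Saturday's | 8.00 | 4.1 | 79.6 |
| Monday's | 0.667 | 1.8 | 90.3 |
| Monday's | 1.00 | 2.0 | 86.9 |
| Monday's | 2.00 | 5.8 | 79.4 |
| Monday's | 3.00 | 7.4 | 77.8 |
| Monday's | 5.00 | 9.5 | 73.9 |
| Monday's | 8.00 | 10.7 | 72.7 |
| Friday's | 1.50 | 8.8 | 79.0 |
| Friday's | 3.00 | 15.3 | 71.3 |
| Friday's | 5.00 | 18.9 | 66.7 |
| Friday's | 6.00 | 19.6 | 65.9 |
| Friday's | 8.00 | 20.6 | 64.6 |

(readings scatter by 0.5 percentage points)

- the earlier runs were read with a standard deviation of 0.5 points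

- apparent order in reagent when 30% of the substrate are converted (percent change of the rate of making target for one percent more reagent charged)

Friday's target gains 15.3% in the first 3.00 h and 4.3 points in the next span of that length. So I read that Friday's pace of making target halves every 1.64 h: that time is the stall half-life. Friday's run is the one run at 1.8 equiv, and it shares no c(substrate) with Saturday's or Monday's, so I read no order of my own. I commit to the clock.

The forecast expects 0.5 and adds: “this is poorly determined”.

The flask gives 0.39. At 1.08 h the flask's catalyst intermediate falls back 0.73 times as fast as it goes on to target.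

    substrate + free catalyst ⇌ free catalyst + open intermediate (K = 1.50, k = 490 M⁻¹ h⁻¹)
    free catalyst + open intermediate ⇌ catalyst intermediate (K = 7.60 M⁻¹, k = 2700 M⁻¹ h⁻¹)
    reagent + catalyst intermediate → free catalyst + target (k = 5700 M⁻¹ h⁻¹)
    free catalyst → spent catalyst (k = 0.510 h⁻¹)

At 8.00 h the substrate in the flask has a half-life of 150 h by its forward step alone, far longer than the stall half-life of 1.64 h read from Friday's run, and the flask keeps 66% of its substrate with 97.9% of its catalyst spent. The flask reaches 30% conversion at 3.48 h, 2.13 of Friday's stall half-lives in; if a dying catalyst's work scales with its charge, twice the free catalyst gets there in 0.330 of that time, and the flask run with twice the free catalyst gives 0.307.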